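**Plan**

Carotenoid numbering is used: unprimed atoms belong to the half with the acylated ring A, primed atoms to the half with ring B. Retrosynthetic cuts, in order: C15'–C14' (single bond between two sp2 carbons), C15=C15', the ester C(=O)–O bond at C3, C11=C12, C6–C7.
Forward: no ring is built. Ring A is bought as ketoisophorone and ring B comes inside all-trans-retinoic acid. The chain is joined as C9 + C6 (Stille) to C15, + C5 (Wittig) to C20, acylation, + C1 (Takai) to a C21 iodide, + C19 to the C40 skeleton.
Enabling feature: C14' is the α-carbon of retinoic acid, and its carboxyl carbon sits where C15' must be attached. Attack of divalent palladium at C14' puts charge on tertiary C13', which is conjugated through C12'=C11', C10'=C9' and C8'=C7' with C6'=C5' of ring B. CO2 should therefore leave far more easily than from a simple acrylic acid.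
One event thus brings in ring B, 19 carbons and four E double bonds from an unmodified commercial acid, needs no organometallic reagent, and removes its own activating group as CO2.
Stereochemistry: C3 (R) comes from the two-enzyme reduction of ketoisophorone to (4R,6R)-actinol, and the second centre is erased later. The 9Z alkene is bought in palmitoleic acid. The E alkenes come from the building blocks, stereoretentive couplings, the Takai step and a final thermal equilibration.

Key step: step 10

Assumption: (E)-4,4-dimethoxy-2-methylbut-2-enal, an industrial C5 carotenoid building block, is taken as purchasable, and all polyene steps are run under argon in dim light.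

Step 1
Reactants: 1 ketoisophorone
Product: 3 (4R,6R)-actinol, via (6R)-levodione 2 (not isolated)
Conditions: ene-reductase (old yellow enzyme class, OYE2), NADP+ (cat.), glucose dehydrogenase, D-glucose (2.2 equiv), phosphate buffer pH 7, 30 °C; then levodione reductase (NADH-dependent short-chain ketoreductase), NAD+ (cat.), same recycling system
Reagents that add atoms: none
Why: The flavin ene-reductase should add H2 in net trans fashion across C2=C3 and set 6R, after which the ketoreductase should reduce only the unhindered C4 carbonyl to the 4R alcohol, a known sequence of enzymatic C=C and C=O reduction.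

Step 2
Reactants: 3 (4R,6R)-actinol
Product: 4 (4R,6R)-2,2,6-trimethyl-4-(triethylsilyloxy)cyclohexan-1-one
Conditions: TESCl, imidazole, CH2Cl2, 0 °C to rt
Reagents that add atoms: chlorotriethylsilane (TESCl), CC[Si](Cl)(CC)CC
Why: Imidazole-promoted silylation of a secondary alcohol masks the OH for the strong-base step, and TES is chosen because it falls off in the acid of step 6.

Step 3
Reactants: 4 silyloxy ketone
Product: 6 ring A enol triflate, via lithium enolate 5 (not isolated)
Conditions: LiN(iPr)2 (commercial solution), THF, −78 to 0 °C; then PhNTf2, 0 °C to rt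
Reagents that add atoms: N-phenylbis(trifluoromethanesulfonimide) (PhNTf2), FC(F)(F)S(=O)(=O)N(c1ccccc1)S(=O)(=O)C(F)(F)F
Why: Only one α-carbon bears hydrogen, so a single enolate forms, and its O-sulfonylation (enol triflate formation) fixes the ring double bond at carotenoid C5=C6 and erases the methyl-bearing stereocentre without touching C3.

Step 4
Reactants: 7 (E)-3-methylpent-2-en-4-yn-1-ol
Product: 8 (2E,4E)-3-methyl-5-(tributylstannyl)penta-2,4-dien-1-ol
Conditions: Bu3SnH, PdCl2(PPh3)2 (2 mol %), THF, 0 °C
Reagents that add atoms: tributyltin hydride, CCCC[SnH](CCCC)CCCC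
Why: Palladium-catalysed syn hydrostannation of a terminal alkyne should place tin at the open terminus because the inner carbon carries the branched alkenyl group, giving the 4E stannane, with any internal regioisomer removed by chromatography.

Step 5
Reactants: 6 ring A enol triflate; 8 dienylstannane
Product: 9 (2E,4E)-3-methyl-5-[(4R)-2,6,6-trimethyl-4-(triethylsilyloxy)cyclohex-1-en-1-yl]penta-2,4-dien-1-ol
Conditions: Pd2(dba)3 (2.5 mol %), AsPh3 (20 mol %), NMP, 65 °C
Reagents that add atoms: none
Why: Stille coupling of the parent trimethylcyclohexenyl triflate with dienylstannanes is closely precedented under weak-donor-ligand conditions, retains the stannane geometry and forms C6–C7.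

Step 6
Reactants: 9 C15 allylic alcohol
Product: 10 (3R)-3-hydroxy-C15 triphenylphosphonium bromide
Conditions: PPh3·HBr (1.2 equiv), MeOH, rt
Reagents that add atoms: triphenylphosphine hydrobromide, [Br-].c1ccc(cc1)[PH+](c1ccccc1)c1ccccc1
Why: Acid ionises the allylic alcohol to a trienyl cation that PPh3 captures at the unhindered terminus C11 (standard allylic phosphonium salt formation of retinoid chemistry), while the slight excess of acid in methanol removes the TES ether.

Step 7
Reactants: 10 C15 phosphonium bromide; 11 (E)-4,4-dimethoxy-2-methylbut-2-enal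
Product: 14 (3R)-all-E-3-hydroxyretinal, via C15 phosphorus ylide 12 (not isolated), via hydroxyretinal dimethyl acetal 13 (not isolated)
Conditions: NaOMe (1.1 equiv), MeOH–CH2Cl2, 0 °C to rt; then 1 M aq. HCl, THF, rt; chromatography
Reagents that add atoms: water, O
Why: Wittig olefination of the semistabilised C15 ylide with the C5 aldehyde forms C11=C12 (the industrial C15 + C5 retinoid pattern), and the dilute acid unmasks the aldehyde and helps convert the hindered 11Z isomer into 11E, with remaining Z isomers removed by chromatography.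

Step 8
Reactants: 14 (3R)-3-hydroxyretinal; 15 palmitoleic acid
Product: 16 (3R)-3-[(9Z)-hexadec-9-enoyloxy]retinal
Conditions: DCC, DMAP (cat.), CH2Cl2, 0 °C to rt
Reagents that add atoms: none
Why: Steglich esterification acylates at oxygen, so C3 keeps its R configuration, and neither the polyenal nor the 9Z alkene is affected.

Step 9
Reactants: 16 acyloxyretinal
Product: 17 C21 (E)-hexaenyl iodide
Conditions: CrCl2 (8 equiv), CHI3 (2.5 equiv), THF–dioxane, 0 °C; short filtration, used at once
Reagents that add atoms: iodoform, IC(I)I
Why: In the Takai olefination the geminal dichromium species from CHI3 adds to the aldehyde and eliminates to the E-alkenyl iodide, which installs C15', while esters and isolated alkenes are inert to CrCl2.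

Step 10
Reactants: 17 C21 (E)-hexaenyl iodide; 18 all-trans-retinoic acid
Product: 20 (3R)-β-cryptoxanthin palmitoleate (target), via lithium retinoate 19 (not isolated)
Conditions: Pd(OAc)2 (10 mol %), AsPh3 (20 mol %), LiOAc (2.5 equiv), LiCl (1 equiv), BHT (trace), degassed DMF–DMSO (20:1), 90 °C; then heptane, 95 °C, 2 h; chromatography, crystallisation from acetone–MeOH at −20 °C
Reagents that add atoms: none
Why: Proposed new method: zerovalent palladium should insert into the C15'–I bond of 17 with retention, and exchange of iodide for retinoate 19 should give an alkenylpalladium carboxylate. The divalent metal should then shift from oxygen to the ipso carbon C14', because the charge building at C13' is tertiary and spread over C12'=C11', C10'=C9', C8'=C7' and C6'=C5' of ring B; loss of CO2 gives a dialkenylpalladium, and reductive elimination forms C15'–C14'. The closest known reaction types are the palladium-catalysed decarboxylative coupling of electron-rich cinnamic and 5-arylpenta-2,4-dienoic acids with alkenyl bromides to dienes and trienes, and the decarboxylative palladation of electron-rich arenecarboxylic acids; new here are the β-methyl-branched aliphatic polyenoic acid and the polyenyl iodide. No ring is closed and no stereocentre is made, and C3 with its homoallylic ester lies far from the reacting ends. Cross-selectivity is secured by the two different roles (one C–I bond, one carboxylate), and site selectivity by the carboxyl group, which binds the metal and marks C14' alone among the sp2 carbons of both polyenes. C15=C15' should keep its E geometry, whereas C13'=C14' may partly scramble in the cation-like stage, which is why the crude product is digested in hot heptane, since 13'Z is an unhindered cis form that equilibrates thermally toward all-E.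

**Compound list**

1 | ketoisophorone (2,6,6-trimethylcyclohex-2-ene-1,4-dione) | CC1=CC(=O)CC(C)(C)C1=O | starting material
2 | (6R)-levodione ((6R)-2,2,6-trimethylcyclohexane-1,4-dione) | C[C@@H]1CC(=O)CC(C)(C)C1=O | intermediate
3 | (4R,6R)-actinol ((4R,6R)-4-hydroxy-2,2,6-trimethylcyclohexan-1-one) | O[C@@H]1C[C@@H](C)C(=O)C(C)(C)C1 | intermediate
4 | (4R,6R)-2,2,6-trimethyl-4-(triethylsilyloxy)cyclohexan-1-one | CC[Si](CC)(CC)O[C@@H]1C[C@@H](C)C(=O)C(C)(C)C1 | intermediate
5 | lithium enolate of 4 | CC[Si](CC)(CC)O[C@@H]1CC(C)=C([O-])C(C)(C)C1.[Li+] | intermediate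
6 | (4R)-2,6,6-trimethyl-4-(triethylsilyloxy)cyclohex-1-en-1-yl trifluoromethanesulfonate | CC[Si](CC)(CC)O[C@@H]1CC(C)=C(OS(=O)(=O)C(F)(F)F)C(C)(C)C1 | intermediate
7 | (E)-3-methylpent-2-en-4-yn-1-ol | C#C/C(C)=C/CO | starting material
8 | (2E,4E)-3-methyl-5-(tributylstannyl)penta-2,4-dien-1-ol | CCCC[Sn](CCCC)(CCCC)/C=C/C(C)=C/CO | intermediate
9 | (2E,4E)-3-methyl-5-[(4R)-2,6,6-trimethyl-4-(triethylsilyloxy)cyclohex-1-en-1-yl]penta-2,4-dien-1-ol | CC[Si](CC)(CC)O[C@@H]1CC(C)=C(/C=C/C(C)=C/CO)C(C)(C)C1 | intermediate
10 | [(2E,4E)-5-[(4R)-4-hydroxy-2,6,6-trimethylcyclohex-1-en-1-yl]-3-methylpenta-2,4-dien-1-yl]triphenylphosphonium bromide | O[C@@H]1CC(C)=C(/C=C/C(C)=C/C[P+](c2ccccc2)(c2ccccc2)c2ccccc2)C(C)(C)C1.[Br-] | intermediate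
11 | (E)-4,4-dimethoxy-2-methylbut-2-enal | O=C/C(C)=C/C(OC)OC | starting material
12 | C15 phosphorus ylide from 10 | O[C@@H]1CC(C)=C(/C=C/C(C)=C/C=P(c2ccccc2)(c2ccccc2)c2ccccc2)C(C)(C)C1 | intermediate
13 | (3R)-3-hydroxyretinal dimethyl acetal (drawn all-E) | O[C@@H]1CC(C)=C(/C=C/C(C)=C/C=C/C(C)=C/C(OC)OC)C(C)(C)C1 | intermediate
14 | (3R)-all-E-3-hydroxyretinal | O[C@@H]1CC(C)=C(/C=C/C(C)=C/C=C/C(C)=C/C=O)C(C)(C)C1 | intermediate
15 | palmitoleic acid ((9Z)-hexadec-9-enoic acid) | CCCCCC/C=C\CCCCCCCC(=O)O | starting material
16 | (3R)-3-[(9Z)-hexadec-9-enoyloxy]retinal | CCCCCC/C=C\CCCCCCCC(=O)O[C@@H]1CC(C)=C(/C=C/C(C)=C/C=C/C(C)=C/C=O)C(C)(C)C1 | intermediate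
17 | (1R)-4-[(1E,3E,5E,7E,9E)-10-iodo-3,7-dimethyldeca-1,3,5,7,9-pentaen-1-yl]-3,5,5-trimethylcyclohex-3-en-1-yl (9Z)-hexadec-9-enoate | CCCCCC/C=C\CCCCCCCC(=O)O[C@@H]1CC(C)=C(/C=C/C(C)=C/C=C/C(C)=C/C=C/I)C(C)(C)C1 | intermediate
18 | all-trans-retinoic acid | OC(=O)/C=C(C)/C=C/C=C(C)/C=C/C1=C(C)CCCC1(C)C | starting material
19 | lithium all-trans-retinoate | [Li+].[O-]C(=O)/C=C(C)/C=C/C=C(C)/C=C/C1=C(C)CCCC1(C)C | intermediate
20 | (3R)-β,β-caroten-3-yl (9Z)-hexadec-9-enoate ((3R)-β-cryptoxanthin palmitoleate) | CCCCCC/C=C\CCCCCCCC(=O)O[C@@H]1CC(C)=C(/C=C/C(C)=C/C=C/C(C)=C/C=C/C=C(C)/C=C/C=C(C)/C=C/C2=C(C)CCCC2(C)C)C(C)(C)C1 | target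

Total step count: 10. Longest linear sequence: 9 (steps 1, 2, 3, 5, 6, 7, 8, 9, 10).

**Steps most likely to fail**

Step 10 (labelled step). The palladium carboxylate may be lost before CO2 leaves. The possible processes are protodecarboxylation of the retinoate, reductive homocoupling of the iodide, and thermal decay of the polyenylpalladium species. The fallback forms the same C15'–C14' bond by known chemistry, zirconium-catalysed methylalumination followed by Negishi coupling. It sets out from 17 and comes back at 20. Commercial β-apo-13-carotenone F1 (the C18 methyl ketone of the ring B series) is treated with LiN(iPr)2 and ClP(O)(OEt)2 to give the enol phosphate F2. Excess LiN(iPr)2 eliminates F2 to the terminal enyne F3. Me3Al with catalytic Cp2ZrCl2 in CH2Cl2 adds methyl and aluminium syn across the alkyne to give the E-alkenylalane F4, so the C13' methyl group and the 13'E geometry are set together. After excess Me3Al is removed in vacuo, F4 is coupled with 17 (ZnCl2, Pd2(dba)3, P(2-furyl)3, THF–DMF, rt), conditions that esters tolerate.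

Step 9. The polyenal may undergo pinacol-type reductive coupling by CrCl2, the E selectivity may erode on so extended an aldehyde, or the light-sensitive iodide may decay during isolation. The fallback replaces the one-carbon olefination by an alkyne route. It sets out from 14 and comes back at 17. Lithiated TMSCHN2 (Colvin homologation, two equivalents because of the free OH, THF, −78 °C to rt) turns 14 into the terminal enyne alcohol F5. Steglich esterification with 15 gives the enyne ester F6. Cp2Zr(H)Cl (1.1 equiv, THF, rt) hydrozirconates the terminal alkyne syn, with the metal at the terminus, to give the alkenylzirconocene F7, faster than it attacks the ester or the internal alkene. I2 (1.0 equiv, −78 °C) cleaves the C–Zr bond with retention to give 17.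

Step 5. Oxidative addition into the tetrasubstituted enol triflate, which is flanked on both sides, may be too slow, so that protodestannylation and homocoupling of 8 take over. The fallback forms C6–C7 by carbonyl addition in place of cross-coupling. It sets out from 4 (with 7) and comes back at 10. The dilithio derivative of 7 (n-BuLi, 2 equiv, THF, −78 °C) adds to ketone 4 to give the propargylic diol F8, as epimers at the carbinol carbon, which is of no consequence. NaAlH2(OCH2CH2OMe)2 in THF reduces the propargylic alkyne by trans hydroalumination to the E,E-dienediol F9. PPh3·HBr in MeOH then dehydrates the tertiary allylic alcohol toward C5, forms the phosphonium salt at C11 and removes the TES ether in one operation to give 10.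

**Further compounds**

F1 | step 10 | β-apo-13-carotenone ((3E,5E,7E)-6-methyl-8-(2,6,6-trimethylcyclohex-1-en-1-yl)octa-3,5,7-trien-2-one, bought) | CC(=O)/C=C/C=C(C)/C=C/C1=C(C)CCCC1(C)C
F2 | step 10 | diethyl enol phosphate of F1 | C=C(OP(=O)(OCC)OCC)/C=C/C=C(C)/C=C/C1=C(C)CCCC1(C)C
F3 | step 10 | C18 terminal enyne, 2-[(1E,3E,5E)-3-methylocta-1,3,5-trien-7-yn-1-yl]-1,3,3-trimethylcyclohex-1-ene | C#C/C=C/C=C(C)/C=C/C1=C(C)CCCC1(C)C
F4 | step 10 | C19 (E)-alkenyldimethylalane | C[Al](C)/C=C(C)/C=C/C=C(C)/C=C/C1=C(C)CCCC1(C)C
F5 | step 9 | (3R)-3-hydroxy C21 terminal enyne | O[C@@H]1CC(C)=C(/C=C/C(C)=C/C=C/C(C)=C/C#C)C(C)(C)C1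
F6 | step 9 | palmitoleate of F5 | CCCCCC/C=C\CCCCCCCC(=O)O[C@@H]1CC(C)=C(/C=C/C(C)=C/C=C/C(C)=C/C#C)C(C)(C)C1
F7 | step 9 | (E)-alkenylzirconocene chloride from F6 | CCCCCC/C=C\CCCCCCCC(=O)O[C@@H]1CC(C)=C(/C=C/C(C)=C/C=C/C(C)=C/C=C/[Zr](Cl)(C2C=CC=C2)C2C=CC=C2)C(C)(C)C1
F8 | step 5 | (4R,6R)-1-[(E)-5-hydroxy-3-methylpent-3-en-1-yn-1-yl]-2,2,6-trimethyl-4-(triethylsilyloxy)cyclohexan-1-ol (epimers at C1) | CC[Si](CC)(CC)O[C@@H]1C[C@@H](C)C(O)(C#C/C(C)=C/CO)C(C)(C)C1
F9 | step 5 | (4R,6R)-1-[(1E,3E)-5-hydroxy-3-methylpenta-1,3-dien-1-yl]-2,2,6-trimethyl-4-(triethylsilyloxy)cyclohexan-1-ol (epimers at C1) | CC[Si](CC)(CC)O[C@@H]1C[C@@H](C)C(O)(/C=C/C(C)=C/CO)C(C)(C)C1
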